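(The rate constants come from no measurement; the result is computed.)

**The question.** How far has Z gone at 80 s, and how much of the D in solution still stands free?

Z 0.40 M; J 0.400 M; time 80 s

    2 Z → Z2 (k1 = 0.15 M⁻¹ s⁻¹)
    D + Q ⇌ D.Q, settled at all times (K2 = 6900 M⁻¹)
    Z + D → Q + X (k3 = 0.42 M⁻¹ s⁻¹)
    J ⇌ D, rate k4*(cs4 - [D]) while solid is left; crystals form when [D] > cs4 (cs4 = 0.16 M, k4 = 1.2 s⁻¹)

- part of the Z that has reacted at 80 s
- share of free D in free D and D.Q together, at 80 s

- in percentages every species weighs as the Z in it: one Z2 counts as two
- a step written with two of one species runs at k times the square of its concentration and takes two of it each time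
- as a solid, counted per litre of solution: J
- at the start none of J is in solution
- run time (flask): 80 s

**Counting turnovers.** I count turnovers of Z + D → Q + X. Each takes one D, and with K2 at 6900 M⁻¹ the Q it makes takes a second D into D.Q, so a turnover costs two D. The charge of J therefore pays for 0.200 M of turnovers: this is the turnover ceiling. The ceiling assumes that Q stays bound as D.Q, and it is lower than the charge of Z, 0.40 M.

**The bracket.** The step with D adds to the loss of Z, so dimerisation by itself gives a floor: at least 90.6% reacted. [D] stays at or below 0.16 M; holding it there makes that step pseudo-first-order, and both steps together give a top of 99.8%.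

The count lowers that top. Once the solid is gone, [D] is the charge minus two per turnover, so the solid lasts at least until 0.120 M of turnovers, and after it has gone [D] falls. I expect this early, since the half-life of D by that step, with the other concentrations as charged, is 4.1 s. The share of free D at that point is 57.1%, and it falls as the turnovers near the ceiling. By hand I go no tighter.

**The forecast.** The forecast gives 96.8% and 11%, within both brackets, and calls free D “a small difference between large terms”.

**The result.** The flask gives 97.0% and 12.5%. Its X at 80.0 s is 46.8%, or 0.187 M, just under the ceiling, with J at 0%. The neighbour flask, charged with 0.16 M of Z, has its Z below the same ceiling, and there Z runs out first, with 0.30% left. Its X reaches 0.115 M, short of the 0.120 M that the solid lasts to, and J stands at 2.35% of its charge and [D] at 0.160 M. With [D] at the solubility and D.Q equal to X, the count's share of 58.1% stands beside that flask's 58.1%.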